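The route disconnects the C3–C4 bond of ring A. Ring B with its substituents is (S)-carvone: the ring carbons are C5–C10, the ring methyl is C17, and the isopropenyl group supplies C4, C18 and C19. Because the C3 carbinol is bonded to the fully substituted C4, an iron-hydride hydrogen-atom transfer to the isopropenyl group gives a tertiary C4 radical that adds 6-exo to a C3 aldehyde. That one operation forms C3–C4, closes ring A as the trans-decalin and sets the C3 hydroxyl. The precursor is carvone carrying at C10 a methyl group and a 3-oxopropyl arm anti to the isopropenyl group. The surviving enone is converted into the C9 side chain and the C17 aldehyde.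

Key step: step 5

Remark: atoms carry labdane numbers (ring A: C1–C5 and C10; ring B: C5–C10; C17 on C8; C18 and C19 on C4; C20 on C10; chain C11–C16 on C9). The target has the (5S,10S) configuration of the enantiomeric labdane series, which corresponds to (S)-carvone. The epimer ratio at C10 after step 1 is assumed not to matter, because step 2 passes through the planar enolate.

Step 1
Reactants: 1 (S)-carvone; 2 iodomethane
Product: 4 6-methylcarvone (both C6 epimers), via lithium enolate 3 (not isolated)
Conditions: LiN(i-Pr)2 (1.05 equiv), THF, −78 °C; then MeI, −78 to 0 °C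
Reagents that add atoms: none
Why: Enolate alkylation, in which the lithium amide removes a proton kinetically from the α′ methylene (future C10) to give the cross-conjugated enolate, which is C-methylated; the new centre forms as an epimer mixture that is made planar again in step 2.

Step 2
Reactants: 4 6-methylcarvone; 5 allyl bromide
Product: 7 (5R,6R)-6-allyl-2,6-dimethyl-5-(prop-1-en-2-yl)cyclohex-2-en-1-one, via lithium enolate 6 (not isolated)
Conditions: LiN(i-Pr)2 (1.1 equiv), THF, −78 to 0 °C; then allyl bromide, DMPU, −78 °C to rt
Reagents that add atoms: none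
Why: Enolate alkylation forming the quaternary C10, in which allyl bromide should attack the tetrasubstituted enolate on the face away from the neighbouring isopropenyl group at C5, so that the three-carbon arm (future C1–C3) ends anti to isopropenyl and the methyl (C20) syn, the relationship that later becomes the trans ring fusion.

Step 3
Reactants: 7 allyl methyl carvone
Product: 9 (5R,6R)-6-(3-hydroxypropyl)-2,6-dimethyl-5-(prop-1-en-2-yl)cyclohex-2-en-1-one, via alkyldisiamylborane 8 (not isolated)
Conditions: disiamylborane (from BH3·SMe2 and 2-methylbut-2-ene, THF, 0 °C), 0 °C; then NaBO3·4H2O, H2O, rt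
Reagents that add atoms: sodium perborate, [Na+].[Na+].O[B-]1(O)OO[B-](O)(O)OO1
Why: Brown hydroboration–oxidation, in which the bulky dialkylborane should add anti-Markovnikov to the unhindered monosubstituted allyl alkene far faster than to the hindered 1,1-disubstituted isopropenyl group, the trisubstituted enone alkene or the flanked C9 carbonyl, while the perborate oxidation avoids the strongly alkaline peroxide that would epoxidise the enone.

Step 4
Reactants: 9 hydroxypropyl enone
Product: 10 3-[(1R,6R)-1,3-dimethyl-2-oxo-6-(prop-1-en-2-yl)cyclohex-3-en-1-yl]propanal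
Conditions: Dess–Martin periodinane, CH2Cl2, 0 °C to rt
Reagents that add atoms: none
Why: Dess–Martin oxidation should convert the primary alcohol into the aldehyde under neutral conditions without over-oxidation and without touching the two alkenes or the enone.

Step 5
Reactants: 10 aldehyde with isopropenyl group
Product: 11 (4aR,6R,8aR)-6-hydroxy-2,5,5,8a-tetramethyl-4a,5,6,7,8,8a-hexahydronaphthalen-1(4H)-one
Conditions: Fe(acac)3 (0.5 equiv), PhSiH3 (2.5 equiv), EtOH (0.02 M), 60 °C, argon
Reagents that add atoms: none
Why: An iron hydride formed from Fe(acac)3 and PhSiH3 in ethanol transfers a hydrogen atom to the terminal carbon of the isopropenyl group (Markovnikov), the tertiary C4 radical adds to the aldehyde carbon C3, and the alkoxy radical is reduced by divalent iron to the alkoxide and protonated by ethanol, which pulls the reversible addition forward. The closest known reaction type is the iron-hydride hydrogen-atom-transfer reductive cyclisation of alkene-tethered ketones to cyclic alcohols, together with the intermolecular iron-hydride coupling of alkenes with aldehydes. Ring A closes in the 6-exo-trig mode onto the carbonyl carbon through a chair transition state. The trans ring fusion is already fixed by C5 (chiral pool) and C10 (step 2), because the C4 radical centre and the C1–C3 arm are both equatorial on ring B; the new C3 centre is controlled by this chair, in which the carbonyl oxygen should take the equatorial site and so avoid the axial hydrogens at C1 and C5. The step needs hydrogen-atom transfer to the isopropenyl group and attack on the aldehyde, both in preference to the enone; the substrate secures this because the enone alkene is electron-poor, trisubstituted and hindered, and because every path from C4 to an enone carbon would close a four-membered or a strained bridged five-membered ring.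

Step 6
Reactants: 11 hydroxy enone
Product: 12 O3-tert-butyldimethylsilyl ether of 11
Conditions: TBSOTf, 2,6-lutidine, CH2Cl2, 0 °C
Reagents that add atoms: tert-butyldimethylsilyl triflate, CC(C)(C)[Si](C)(C)OS(=O)(=O)C(F)(F)F
Why: Silyl ether formation with the silyl triflate, which is reactive enough for the secondary hydroxyl next to the gem-dimethyl carbon, masks O3 against the hydride, amide base, ylide and oxidant used later.

Step 7
Reactants: 12 silyl ether enone
Product: 14 C9 enol triflate (C8=C9), via lithium enolate 13 (not isolated)
Conditions: LiBH(s-Bu)3 (1.1 equiv), THF, −78 °C; then PhNTf2, −78 °C to rt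
Reagents that add atoms: N-phenylbis(trifluoromethanesulfonimide), O=S(=O)(N(c1ccccc1)S(=O)(=O)C(F)(F)F)C(F)(F)F
Why: Conjugate (1,4) hydride reduction followed by O-sulfonylation of the enolate, in which the bulky borohydride should attack C7 because the C9 carbonyl is shielded by quaternary C10, and the regiodefined C8–C9 enolate is trapped on oxygen as the enol triflate.

Step 8
Reactants: 14 enol triflate
Product: 15 methyl ester on C9 conjugated to C8=C9
Conditions: Pd(OAc)2 (10 mol%), PPh3 (20 mol%), CO (1 atm), MeOH, Et3N, DMF, 60 °C
Reagents that add atoms: carbon monoxide, [C-]#[O+]; methanol, CO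
Why: Palladium-catalysed methoxycarbonylation of the enol triflate (oxidative addition to zerovalent palladium, CO insertion, methanolysis of the acyl palladium) installs C11 as the ester carbon on C9.

Step 9
Reactants: 15 conjugated ester
Product: 17 methyl ester with exocyclic C8=C17 alkene and H-9 anti to C20, via lithium dienolate 16 (not isolated)
Conditions: LiN(i-Pr)2 (2 equiv), DMPU, THF, −78 to −40 °C; then AcOH, THF, −78 °C
Reagents that add atoms: none
Why: Deconjugative protonation of an extended enolate, in which the lithium amide, held by the ester carbonyl, should remove a proton from C17 (the γ-carbon syn to the ester) and kinetic protonation at the α-carbon C9 from the face opposite the axial C20 methyl gives the exocyclic alkene with the ester equatorial and cis to C20, which sets C9.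

Step 10
Reactants: 17 deconjugated ester
Product: 20 cis-fused γ-lactone (C11 carbonyl to O–C17), via alkyl-9-BBN 18 (not isolated), via hydroxy ester 19 (not isolated)
Conditions: 9-BBN (2 equiv), THF, 0 to 60 °C; then NaOH, H2O2, H2O, 0 °C to rt; crude product: PPTS (cat.), toluene, 60 °C
Reagents that add atoms: hydrogen peroxide, OO
Why: Hydroboration–oxidation followed by lactonisation, in which the borane should add to the exocyclic alkene from the face opposite the axial C20 methyl, so that hydrogen enters C8 anti to C20 and C17 ends axial and cis to the C9 ester, and the γ-hydroxy ester closes to the cis-fused lactone, which tells C17 from C11 without a protecting group.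

Step 11
Reactants: 20 lactone
Product: 21 lactol (both anomers)
Conditions: i-Bu2AlH (1.2 equiv), CH2Cl2, −78 °C; Rochelle salt work-up
Reagents that add atoms: none
Why: Partial reduction of the lactone with the aluminium hydride at −78 °C should stop at the lactol because the tetrahedral aluminium hemiacetal does not collapse at this temperature.

Step 12
Reactants: 21 lactol
Product: 23 C9 vinyl compound with axial C8 hydroxymethyl group, via hydroxy aldehyde 22 (not isolated)
Conditions: Ph3PCH3Br (4 equiv), KOt-Bu (3.8 equiv), THF, 0 °C to reflux
Reagents that add atoms: methyltriphenylphosphonium bromide, C[P+](c1ccccc1)(c1ccccc1)c1ccccc1.[Br-]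
Why: Wittig methylenation of the lactol through its open hydroxy aldehyde form converts C11 into the vinyl group (C11=C12) and frees the C17 hydroxyl, while C9 keeps its equatorial substituent, which is also the thermodynamically preferred arrangement should the aldehyde enolise.

Step 13
Reactants: 24 methyl but-2-ynoate
Product: 25 methyl (2Z)-3-iodobut-2-enoate
Conditions: NaI, AcOH, 115 °C
Reagents that add atoms: sodium iodide, [Na+].[I-]
Why: Conjugate hydroiodination of the ynoate, in which iodide adds to the β-carbon and protonation places H and I trans, gives the Z-iodoenoate with iodine cis to the ester.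

Step 14
Reactants: 23 vinyl alcohol; 25 methyl (2Z)-3-iodobut-2-enoate
Product: 27 Z-enoate with axial C8 hydroxymethyl group, via bis-boryl adduct 26 (not isolated)
Conditions: 9-BBN (2.5 equiv), THF, 0 °C to rt; then 25, Pd(dppf)Cl2 (5 mol%), AsPh3 (5 mol%), Cs2CO3, DMF/H2O, rt
Reagents that add atoms: none
Why: B-alkyl Suzuki–Miyaura coupling, in which 9-BBN adds anti-Markovnikov to the vinyl group (and converts the hydroxyl into its borinate) and the primary alkylborane is coupled with the vinyl iodide under palladium catalysis with retention of the alkene geometry, forms C12–C13 and the Z-enoate.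

Step 15
Reactants: 27 hydroxy Z-enoate
Product: 28 C8-epimeric aldehyde (formyl group axial and cis to C20)
Conditions: Dess–Martin periodinane, CH2Cl2, 0 °C to rt
Reagents that add atoms: none
Why: Dess–Martin oxidation of the primary C17 alcohol should give the aldehyde under neutral conditions without isomerising the Z-enoate or cleaving the silyl ether.

Step 16
Reactants: 28 axial aldehyde
Product: 29 O3-silyl ether of the target (formyl group equatorial)
Conditions: K2CO3 (0.3 equiv), MeOH, rt
Reagents that add atoms: none
Why: Base-mediated epimerisation through the aldehyde enolate should move the formyl group from the axial position, where it is 1,3-diaxial to the C20 methyl, to the equatorial position trans to the C9 side chain, which sets C8 under thermodynamic control.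

Step 17
Reactants: 29 silyl ether
Product: 30 target CNP0188570.1
Conditions: HF (48% aq.), MeCN, 0 °C to rt
Reagents that add atoms: none
Why: Acidic fluoride cleavage of the silyl ether (desilylation) frees the C3 hydroxyl under conditions that should leave the aldehyde, the Z-enoate and the already thermodynamic C8 configuration unchanged.

Compound list
1 | (S)-(+)-carvone, (5S)-2-methyl-5-(prop-1-en-2-yl)cyclohex-2-en-1-one | O=C1C(C)=CC[C@H](C(C)=C)C1 | starting material
2 | iodomethane | CI | starting material
3 | lithium enolate of 1 (cross-conjugated, formed at the α′ carbon) | [Li]OC1=C[C@@H](C(C)=C)CC=C1C | intermediate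
4 | (5S,6RS)-2,6-dimethyl-5-(prop-1-en-2-yl)cyclohex-2-en-1-one (6-methylcarvone, both C6 epimers) | O=C1C(C)=CC[C@H](C(C)=C)C1C | intermediate
5 | allyl bromide (3-bromoprop-1-ene) | C=CCBr | starting material
6 | lithium enolate of 4 (tetrasubstituted, planar at the methyl-bearing carbon) | [Li]OC1=C(C)[C@@H](C(C)=C)CC=C1C | intermediate
7 | (5R,6R)-2,6-dimethyl-6-(prop-2-en-1-yl)-5-(prop-1-en-2-yl)cyclohex-2-en-1-one (allyl anti to isopropenyl) | O=C1C(C)=CC[C@H](C(C)=C)[C@@]1(C)CC=C | intermediate
8 | bis(3-methylbutan-2-yl)borane adduct of 7 (boron on the terminal carbon of the former allyl group) | O=C1C(C)=CC[C@H](C(C)=C)[C@@]1(C)CCCB(C(C)C(C)C)C(C)C(C)C | intermediate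
9 | (5R,6R)-6-(3-hydroxypropyl)-2,6-dimethyl-5-(prop-1-en-2-yl)cyclohex-2-en-1-one | O=C1C(C)=CC[C@H](C(C)=C)[C@@]1(C)CCCO | intermediate
10 | 3-[(1R,6R)-1,3-dimethyl-2-oxo-6-(prop-1-en-2-yl)cyclohex-3-en-1-yl]propanal (key-step precursor) | O=C1C(C)=CC[C@H](C(C)=C)[C@@]1(C)CCC=O | intermediate
11 | (4aR,6R,8aR)-6-hydroxy-2,5,5,8a-tetramethyl-4a,5,6,7,8,8a-hexahydronaphthalen-1(4H)-one (trans-fused, C3 hydroxyl equatorial; key-step product) | O=C1C(C)=CC[C@@H]2C(C)(C)[C@H](O)CC[C@@]12C | intermediate
12 | (4aR,6R,8aR)-6-[(tert-butyldimethylsilyl)oxy]-2,5,5,8a-tetramethyl-4a,5,6,7,8,8a-hexahydronaphthalen-1(4H)-one | O=C1C(C)=CC[C@@H]2C(C)(C)[C@H](O[Si](C)(C)C(C)(C)C)CC[C@@]12C | intermediate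
13 | lithium C8=C9 enolate of the 7,8-dihydro ketone derived from 12 (O-lithio at C9) | [Li]OC1=C(C)CC[C@@H]2C(C)(C)[C@H](O[Si](C)(C)C(C)(C)C)CC[C@@]12C | intermediate
14 | C9 enol triflate of the trans-decalin (C8=C9, C17 methyl on C8, O3 silyl ether) | FC(F)(F)S(=O)(=O)OC1=C(C)CC[C@@H]2C(C)(C)[C@H](O[Si](C)(C)C(C)(C)C)CC[C@@]12C | intermediate
15 | methyl ester on C9 of the trans-decalin, conjugated to C8=C9 (C11 is the ester carbon, O3 silyl ether) | COC(=O)C1=C(C)CC[C@@H]2C(C)(C)[C@H](O[Si](C)(C)C(C)(C)C)CC[C@@]12C | intermediate
16 | lithium dienolate of 15 (C9=C11 ketene acetal and exocyclic C8=C17) | [Li]OC(OC)=C1C(=C)CC[C@@H]2C(C)(C)[C@H](O[Si](C)(C)C(C)(C)C)CC[C@@]12C | intermediate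
17 | methyl ester on C9 with exocyclic C8=C17 methylene (H-9 anti to C20, ester equatorial and cis to C20, O3 silyl ether) | COC(=O)[C@@H]1C(=C)CC[C@@H]2C(C)(C)[C@H](O[Si](C)(C)C(C)(C)C)CC[C@@]12C | intermediate
18 | 9-BBN adduct of 17 (boron on C17; C17 axial, cis to C20 and to the C9 ester) | COC(=O)[C@@H]1[C@H](CB3C4CCCC3CCC4)CC[C@@H]2C(C)(C)[C@H](O[Si](C)(C)C(C)(C)C)CC[C@@]12C | intermediate
19 | γ-hydroxy ester (axial C8 hydroxymethyl cis to the equatorial C9 methyl ester) | COC(=O)[C@@H]1[C@H](CO)CC[C@@H]2C(C)(C)[C@H](O[Si](C)(C)C(C)(C)C)CC[C@@]12C | intermediate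
20 | cis-fused γ-lactone between C11 (carbonyl, on C9) and O–C17 (on C8); H-8 and H-9 anti to C20, O3 silyl ether | O=C1OC[C@@H]2CC[C@@H]3C(C)(C)[C@H](O[Si](C)(C)C(C)(C)C)CC[C@@]3(C)[C@H]12 | intermediate
21 | lactol of 20 (C11 hemiacetal, both anomers) | OC1OC[C@@H]2CC[C@@H]3C(C)(C)[C@H](O[Si](C)(C)C(C)(C)C)CC[C@@]3(C)[C@H]12 | intermediate
22 | open form of 21: equatorial C9 formyl group (C11) and axial C8 hydroxymethyl group | O=C[C@@H]1[C@H](CO)CC[C@@H]2C(C)(C)[C@H](O[Si](C)(C)C(C)(C)C)CC[C@@]12C | intermediate
23 | trans-decalin with equatorial C9 vinyl group (C11=C12), axial C8 hydroxymethyl group (cis to C20) and O3 silyl ether | C=C[C@@H]1[C@H](CO)CC[C@@H]2C(C)(C)[C@H](O[Si](C)(C)C(C)(C)C)CC[C@@]12C | intermediate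
24 | methyl but-2-ynoate | CC#CC(=O)OC | starting material
25 | methyl (2Z)-3-iodobut-2-enoate | COC(=O)/C=C(/C)I | intermediate
26 | bis-boryl adduct of 23 (9-BBN on C12, O17 as its 9-BBN borinate) | B1(C2CCCC1CCC2)CC[C@@H]3[C@H](COB4C5CCCC4CCC5)CC[C@@H]6C(C)(C)[C@H](O[Si](C)(C)C(C)(C)C)CC[C@@]36C | intermediate
27 | methyl (2Z)-3-methylpent-2-enoate carrying at C5 the decalin with axial C8 hydroxymethyl group and O3 silyl ether | COC(=O)/C=C(/C)CC[C@@H]1[C@H](CO)CC[C@@H]2C(C)(C)[C@H](O[Si](C)(C)C(C)(C)C)CC[C@@]12C | intermediate
28 | C8 epimer of 29 (formyl group axial, cis to C20 and to the C9 side chain) | COC(=O)/C=C(/C)CC[C@@H]1[C@H](C=O)CC[C@@H]2C(C)(C)[C@H](O[Si](C)(C)C(C)(C)C)CC[C@@]12C | intermediate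
29 | O3-tert-butyldimethylsilyl ether of the target (formyl group equatorial, trans to the C9 side chain) | COC(=O)/C=C(/C)CC[C@@H]1[C@@H](C=O)CC[C@@H]2C(C)(C)[C@H](O[Si](C)(C)C(C)(C)C)CC[C@@]12C | intermediate
30 | methyl (2Z)-5-[(1R,2S,4aS,6R,8aS)-2-formyl-6-hydroxy-5,5,8a-trimethyldecahydronaphthalen-1-yl]-3-methylpent-2-enoate (CNP0188570.1) | COC(=O)/C=C(/C)CC[C@@H]1[C@@H](C=O)CC[C@@H]2C(C)(C)[C@H](O)CC[C@@]12C | target

Total step count: 17.
Longest linear sequence: 16 steps (steps 1–12 and 14–17, from (S)-carvone); step 13 is the only side branch.

Steps most likely to fail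

Step 5. The alkoxy radical formed after ring closure may reopen to the tertiary C4 radical faster than it is reduced, so that plain hydrogenation of the isopropenyl group takes over; the closure may also show poor facial selectivity at C3. The fallback is a halogen-atom-transfer radical cyclisation onto the aldehyde with a tin hydride, which traps the alkoxy radical by direct hydrogen transfer. It sets out from alcohol 9. HBr in CH2Cl2 at −40 °C adds to the isopropenyl group in the Markovnikov sense to give the tertiary bromide alcohol F1. Dess–Martin periodinane then gives the bromo aldehyde F2. Slow addition of Bu3SnH with AIBN in benzene at 80 °C generates the same C4 radical by bromine abstraction, and 6-exo closure comes back to the route at 11. If either closure leaves axial C3 alcohol in the product, the mixture is oxidised with Dess–Martin periodinane to the 3,9-dione F3 and reduced with NaBH4 in MeOH/CH2Cl2 at −78 °C. There the saturated C3 ketone should take hydride axially, while the hindered conjugated C9 ketone should not react; this also ends at 11.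

Step 9. Proton removal may occur at C7 in place of C17, which would lead to the endocyclic C7=C8 isomer, or the β,γ-unsaturated ester may slip back into conjugation during the quench. The fallback is a photochemical deconjugation in place of the anionic one. Irradiation of 15 at 254 nm in hexane with a catalytic amount of 1,2-dimethylimidazole leads, by 1,5-hydrogen transfer to the excited ester carbonyl, to a photodienol. Only C17, the γ-carbon lying next to the ester, can supply that hydrogen, and ketonisation of the dienol gives 17. The fallback sets out from 15, makes no new compound and comes back to the route at 17.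

Step 3. The borane may also add to the isopropenyl group or reduce the C9 carbonyl, and the oxidative work-up may epoxidise the enone. The fallback carries the aldehyde in masked form through the alkylation, so that no hydroboration is needed. It sets out from 4: the enolate 6, made as in step 2, is alkylated with 2-(2-bromoethyl)-1,3-dioxolane (THF/DMPU, −78 °C to rt), again anti to the isopropenyl group, to give the dioxolane F4. PPTS in wet acetone at 50 °C then removes the acetal and comes back to the route at 10.

Further compounds
F1 | step 5 | tertiary bromide alcohol: 9 with a 2-bromopropan-2-yl group in place of isopropenyl | O=C1C(C)=CC[C@H](C(C)(C)Br)[C@@]1(C)CCCO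
F2 | step 5 | bromo aldehyde: 10 with a 2-bromopropan-2-yl group in place of isopropenyl | O=C1C(C)=CC[C@H](C(C)(C)Br)[C@@]1(C)CCC=O
F3 | step 5 | 3,9-dione: (4aR,8aR)-2,5,5,8a-tetramethyl-4a,7,8,8a-tetrahydronaphthalene-1,6(4H,5H)-dione | O=C1C(C)=CC[C@@H]2C(C)(C)C(=O)CC[C@@]12C
F0 | step 9 | none | none
F4 | step 3 | dioxolane: 6-methylcarvone carrying a 2-(1,3-dioxolan-2-yl)ethyl group on the quaternary carbon, anti to isopropenyl | O=C1C(C)=CC[C@H](C(C)=C)[C@@]1(C)CCC2OCCO2
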